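The benzene ring is disconnected at C1–C6 (ring numbered C1 pentadecyl, C3 OH, C5 OMe, C6 OAc). The meta array C1-alkyl/C3-O/C5-O is a resorcylate pattern, and the C6 oxygen can be carried as a carboxyl carbon. The key step folds an open-chain diketo-dioxinone, in which the palmitoyl ketone (future C1) faces the dioxinone α-carbon (future C6), into the arene by aldol closure and dehydration. One operation builds the ring, fixes the chain position and delivers the two phenols differentiated, one free and one locked in an acetonide with the carboxyl. The carboxyl is then reduced to an aldehyde and exchanged for oxygen by Dakin oxidation.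

Key step: step 3

Remark: the target has no stereocentre; the only stereogenic carbons on the route (C5 of adduct 8, C4 of lactolate 11) arise as racemates and disappear within the same step.

Step 1
Reactants: 1 2,2,6-trimethyl-4H-1,3-dioxin-4-one; 2 acetyl chloride
Product: 4 2,2-dimethyl-6-(2-oxopropyl)-4H-1,3-dioxin-4-one, via lithium dienolate 3 (not isolated)
Conditions: LiN(SiMe3)2 (1 equiv. per 1), THF, −78 °C; then 2 (0.5 equiv.), −78 °C; aq. NH4Cl
Reagents that add atoms: none
Why: The kinetic lithium dienolate 3 reacts with the acid chloride at its terminal (γ) carbon in a Claisen-type C-acylation, the second equivalent of 3 taking up the acidic proton of the β-keto product so that it is not acylated again.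

Step 2
Reactants: 4 2,2-dimethyl-6-(2-oxopropyl)-4H-1,3-dioxin-4-one; 5 palmitoyl chloride (hexadecanoyl chloride)
Product: 7 6-(2,4-dioxononadecyl)-2,2-dimethyl-4H-1,3-dioxin-4-one, via dilithium dianion 6 (not isolated)
Conditions: LiN(iPr)2 (2.1 equiv.), THF, −78 °C; then 5 (0.5 equiv.), −78 °C; aq. NH4Cl; crude 7 used directly
Reagents that add atoms: none
Why: Two equivalents of amide base convert 4 into the β-dicarbonyl-type dianion 6, whose last-formed and most nucleophilic terminal carbanion undergoes Claisen-type C-acylation with the acid chloride, while the surplus dianion deprotonates the product and so shields it from a second acylation.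

Step 3
Reactants: 7 6-(2,4-dioxononadecyl)-2,2-dimethyl-4H-1,3-dioxin-4-one
Product: 9 7-hydroxy-2,2-dimethyl-5-pentadecyl-4H-1,3-benzodioxin-4-one, via aldol adduct 8 (not isolated)
Conditions: Et3N, CH2Cl2, rt; aq. HCl work-up
Reagents that add atoms: none
Why: Triethylamine deprotonates the methylene between the dioxinone and the internal ketone of 7, and the resulting vinylogous enolate adds through the dioxinone α-carbon (future ring C6) to the pentadecyl ketone carbon (future C1) in an intramolecular aldol reaction; loss of water from 8 and enolisation of the remaining ring ketone (future C3–OH) then give the arene. The closest known reaction type is the base-mediated aldol cyclisation–aromatisation of poly-β-carbonyl chains, as used to make acetonide-protected resorcylates from diketo-dioxinones. The carbocycle is closed in a 6-(enolendo)-exo-trig mode. No stereocentre remains in 9, since the carbinol carbon of 8 forms as a racemate and is lost on dehydration. The step needs C- over O-cyclisation and closure onto the terminal ketone only: working at room temperature keeps the dioxinone from fragmenting to an acylketene (the entry to pyranones), and the nucleophilic carbon can reach only the terminal ketone through a six-membered transition state, the internal ketone lying too close and being largely enolised. Because the carboxyl carbon and its ortho oxygen stay tied in the acetonide, the C3 hydroxyl should emerge as the only free phenol.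

Step 4
Reactants: 9 7-hydroxy-2,2-dimethyl-5-pentadecyl-4H-1,3-benzodioxin-4-one
Product: 10 7-(benzyloxy)-2,2-dimethyl-5-pentadecyl-4H-1,3-benzodioxin-4-one
Conditions: BnBr, K2CO3, DMF, rt
Reagents that add atoms: benzyl bromide, BrCc1ccccc1
Why: Williamson etherification of the only acidic O–H, a phenol para to the carbonyl, with a reactive benzylic bromide, the acetonide lactone being inert to carbonate in an aprotic solvent.

Step 5
Reactants: 10 7-(benzyloxy)-2,2-dimethyl-5-pentadecyl-4H-1,3-benzodioxin-4-one
Product: 12 4-(benzyloxy)-2-hydroxy-6-pentadecylbenzaldehyde, via aluminium lactolate 11 (not isolated)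
Conditions: iBu2AlH, CH2Cl2, −78 °C; then aq. potassium sodium tartrate, rt
Reagents that add atoms: none
Why: Hydride delivery to the lactone-type carbonyl gives the aluminium lactolate 11, which persists at −78 °C and on aqueous work-up collapses with loss of acetone to the hydrogen-bonded salicylaldehyde, a known ester-to-aldehyde partial reduction of 2,2-dimethylbenzodioxinones.

Step 6
Reactants: 12 4-(benzyloxy)-2-hydroxy-6-pentadecylbenzaldehyde
Product: 13 4-(benzyloxy)-2-methoxy-6-pentadecylbenzaldehyde
Conditions: MeI, K2CO3, DMF, rt
Reagents that add atoms: iodomethane, CI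
Why: Williamson O-methylation of the sole phenol, whose hydrogen bond to the aldehyde is broken by carbonate in DMF, fixes the C5 methoxy group of the target.

Step 7
Reactants: 13 4-(benzyloxy)-2-methoxy-6-pentadecylbenzaldehyde
Product: 15 4-(benzyloxy)-2-methoxy-6-pentadecylphenol, via aryl formate 14 (not isolated)
Conditions: mCPBA, CH2Cl2, 0 °C to rt; then K2CO3 (cat.), MeOH, rt
Reagents that add atoms: mCPBA (3-chloroperoxybenzoic acid), OOC(=O)c1cccc(Cl)c1
Why: Dakin-type Baeyer–Villiger oxidation, in which the electron-rich aryl group (ortho-methoxy, para-benzyloxy) migrates in the peracid adduct in preference to hydride to give formate 14, which mild base methanolysis cleaves to the phenol at the site of the former carboxyl carbon.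

Step 8
Reactants: 15 4-(benzyloxy)-2-methoxy-6-pentadecylphenol
Product: 16 4-(benzyloxy)-2-methoxy-6-pentadecylphenyl acetate
Conditions: Ac2O, pyridine, DMAP (cat.), CH2Cl2, rt
Reagents that add atoms: acetic anhydride, CC(=O)OC(C)=O
Why: DMAP-catalysed (Steglich-type) O-acylation should acetylate the single phenol even though it is flanked by methoxy and pentadecyl groups.

Step 9
Reactants: 16 4-(benzyloxy)-2-methoxy-6-pentadecylphenyl acetate
Product: 17 4-hydroxy-2-methoxy-6-pentadecylphenyl acetate
Conditions: H2 (1 atm), Pd/C, EtOAc, rt
Reagents that add atoms: none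
Why: Heterogeneous hydrogenolysis of the benzyl aryl ether over palladium on carbon under neutral, non-nucleophilic conditions leaves the aryl acetate, the methyl ether and the saturated chain untouched.

Compound list
1 | 2,2,6-trimethyl-4H-1,3-dioxin-4-one | CC1=CC(=O)OC(C)(C)O1 | starting material
2 | acetyl chloride | CC(Cl)=O | starting material
3 | lithium 2,2-dimethyl-6-methylidene-6H-1,3-dioxin-4-olate (lithium dienolate of 1) | C=C1C=C([O-])OC(C)(C)O1.[Li+] | intermediate
4 | 2,2-dimethyl-6-(2-oxopropyl)-4H-1,3-dioxin-4-one | CC(=O)CC1=CC(=O)OC(C)(C)O1 | intermediate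
5 | palmitoyl chloride (hexadecanoyl chloride) | CCCCCCCCCCCCCCCC(Cl)=O | starting material
6 | dilithium 2,2-dimethyl-6-(2-oxidoprop-2-en-1-ylidene)-6H-1,3-dioxin-4-olate (dianion of 4) | C=C([O-])C=C1C=C([O-])OC(C)(C)O1.[Li+].[Li+] | intermediate
7 | 6-(2,4-dioxononadecyl)-2,2-dimethyl-4H-1,3-dioxin-4-one | CCCCCCCCCCCCCCCC(=O)CC(=O)CC1=CC(=O)OC(C)(C)O1 | intermediate
8 | 5-hydroxy-2,2-dimethyl-5-pentadecyl-5,6-dihydro-4H-1,3-benzodioxine-4,7(8H)-dione (racemic aldol adduct) | CCCCCCCCCCCCCCCC1(O)CC(=O)CC2=C1C(=O)OC(C)(C)O2 | intermediate
9 | 7-hydroxy-2,2-dimethyl-5-pentadecyl-4H-1,3-benzodioxin-4-one | CCCCCCCCCCCCCCCc1cc(O)cc2OC(C)(C)OC(=O)c12 | intermediate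
10 | 7-(benzyloxy)-2,2-dimethyl-5-pentadecyl-4H-1,3-benzodioxin-4-one | CCCCCCCCCCCCCCCc1cc(OCc3ccccc3)cc2OC(C)(C)OC(=O)c12 | intermediate
11 | {[7-(benzyloxy)-2,2-dimethyl-5-pentadecyl-4H-1,3-benzodioxin-4-yl]oxy}bis(2-methylpropyl)alumane (racemic lactolate) | CCCCCCCCCCCCCCCc1cc(OCc3ccccc3)cc2OC(C)(C)OC(O[Al](CC(C)C)CC(C)C)c12 | intermediate
12 | 4-(benzyloxy)-2-hydroxy-6-pentadecylbenzaldehyde | CCCCCCCCCCCCCCCc1cc(OCc2ccccc2)cc(O)c1C=O | intermediate
13 | 4-(benzyloxy)-2-methoxy-6-pentadecylbenzaldehyde | CCCCCCCCCCCCCCCc1cc(OCc2ccccc2)cc(OC)c1C=O | intermediate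
14 | 4-(benzyloxy)-2-methoxy-6-pentadecylphenyl formate | CCCCCCCCCCCCCCCc1cc(OCc2ccccc2)cc(OC)c1OC=O | intermediate
15 | 4-(benzyloxy)-2-methoxy-6-pentadecylphenol | CCCCCCCCCCCCCCCc1cc(OCc2ccccc2)cc(OC)c1O | intermediate
16 | 4-(benzyloxy)-2-methoxy-6-pentadecylphenyl acetate | CCCCCCCCCCCCCCCc1cc(OCc2ccccc2)cc(OC)c1OC(C)=O | intermediate
17 | 4-hydroxy-2-methoxy-6-pentadecylphenyl acetate | CCCCCCCCCCCCCCCc1cc(O)cc(OC)c1OC(C)=O | target

Total step count: 9. Longest linear sequence: 9 steps (1 to 17).

Steps most likely to fail

Step 3. The enolate may close through oxygen to a pyranone, the ring may stall at the hydrated stage, or the dioxinone may degrade before the aldol takes place. The fallback sets out from 7 and abandons the dioxinone-retaining closure. Heating 7 in toluene at 110 °C with benzyl alcohol should expel acetone and trap the acylketene as benzyl 3,5,7-trioxodocosanoate F1. Cs2CO3 in THF followed by aqueous HCl should aromatise this open triketo ester to benzyl 2,4-dihydroxy-6-pentadecylbenzoate F2. Hydrogenolysis (H2, Pd/C, EtOAc) should give 2,4-dihydroxy-6-pentadecylbenzoic acid F3. Acetone with (CF3CO)2O and CF3CO2H should then tie the carboxyl and its ortho hydroxyl into the acetonide, returning to the route at 9.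

Step 2. Proton transfer from the acidic product to unreacted dianion, O-acylation and double acylation may consume the acid chloride and leave little triketide. The fallback sets out from 5, which with MeNHOMe·HCl and K2CO3 in CH2Cl2/H2O should give N-methoxy-N-methylhexadecanamide F4. Addition of this amide to dianion 6 (generated from 4 as before) should stop at the chelated tetrahedral adduct, releasing the ketone only on work-up and returning to the route at 7.

Step 5. Hydride transfer may continue past the lactolate to the benzylic alcohol, or the lactolate may not collapse cleanly to the aldehyde. The fallback sets out from 10 and reduces it exhaustively with LiAlH4 in THF to 5-(benzyloxy)-2-(hydroxymethyl)-3-pentadecylphenol F5. Chemoselective oxidation of the benzylic alcohol with MnO2 in CH2Cl2 should then give the salicylaldehyde, returning to the route at 12.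

Further compounds
F1 | step 3 | benzyl 3,5,7-trioxodocosanoate | CCCCCCCCCCCCCCCC(=O)CC(=O)CC(=O)CC(=O)OCc1ccccc1
F2 | step 3 | benzyl 2,4-dihydroxy-6-pentadecylbenzoate | CCCCCCCCCCCCCCCc1cc(O)cc(O)c1C(=O)OCc2ccccc2
F3 | step 3 | 2,4-dihydroxy-6-pentadecylbenzoic acid | CCCCCCCCCCCCCCCc1cc(O)cc(O)c1C(O)=O
F4 | step 2 | N-methoxy-N-methylhexadecanamide | CCCCCCCCCCCCCCCC(=O)N(C)OC
F5 | step 5 | 5-(benzyloxy)-2-(hydroxymethyl)-3-pentadecylphenol | CCCCCCCCCCCCCCCc1cc(OCc2ccccc2)cc(O)c1CO
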